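The earlier runs and the new flask were computed with constants of no real substance.

A one-step world is the place to start: G and Z give L, L stays dissolved, and a percentage of L turns into a concentration through one factor. That factor is C, the whole charge of G spread over the final volume, 0.00833 M.

| setting | winter | spring | noon | north | south-east | south | north-east | south-west |
|---|---|---|---|---|---|---|---|---|
| G | 0.010 M (fed, over 2.0 h) | 0.010 M (fed, over 2.0 h) | 0.010 M (fed, over 2.0 h) | 0.010 M (fed, over 2.0 h) | 0.010 M (fed, over 2.0 h) | 0.010 M (fed, over 2.0 h) | 0.010 M (fed, over 2.0 h) | 0.010 M (fed, over 2.0 h) |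
| Z | 0.60 equiv | 0.60 equiv | 0.60 equiv | 0.600 equiv | 0.600 equiv | 0.600 equiv | 0.600 equiv | 0.600 equiv |
| E | 0.14 equiv | 0.52 equiv | 1.5 equiv | 0.150 equiv | 0.300 equiv | 0.600 equiv | 1.20 equiv | 2.00 equiv |
| remark | run made earlier; the fed solution adds 0.20 times the starting volume | run made earlier; the fed solution adds 0.20 times the starting volume | run made earlier; the fed solution adds 0.20 times the starting volume | the fed solution adds 0.20 times the starting volume | the fed solution adds 0.20 times the starting volume | the fed solution adds 0.20 times the starting volume | the fed solution adds 0.20 times the starting volume | the fed solution adds 0.20 times the starting volume |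
| time |  |  |  | 12 h | 12 h | 12 h | 12 h | 12 h |

- winter (time / h: L / %, G / %): 0.833: 8.8, 26.8; 2.00: 37.3, 38.7; 4.00: 58.7, 4.1; 6.00: 59.2, 0.8; 8.00: 59.9, 0
- spring (time / h: L / %, G / %): 0.667: 4.2, 23.1; 1.33: 16.7, 34.2; 2.50: 40.3, 21.9; 4.00: 52.1, 3.3; 8.00: 56.3, 0
- noon (time / h: L / %, G / %): 0.833: 3.9, 26.4; 2.00: 20.7, 39.2; 4.00: 34.2, 3.9; 6.00: 35.8, 0.1; 8.00: 35.6, 0

(readings scatter by 0.3 percentage points)

- charges are per starting volume, the dose included; the dosed solution carries all of it
- the numbers in the tables scatter by 0.3 percentage points (one standard deviation)
- percentages count the whole charge, also what has not yet gone in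
- a reading or a percentage of L counts all its forms, free or not
- the concentration of L that is asked is that of its free form alone
- "hardly changes" means that all values lie within two and a half points (for a concentration: within two and a half percent of the largest)

- [L] (only what is free in solution) at the end for north, south-east, south, north-east, south-west, in this order
- how the row runs (hardly changes / falls, then rises / falls all the way / rises all the way / rises, then falls)

The bracket comes from C and the readings. From above, Z at 0.600 equiv is the limiting reagent, so the reckoned ceiling for L in north, free or not, is 0.00500 M. The winter run, with E at 0.14 equiv, reads 59.9 % at 8.00 h, which is 0.00499 M through C. The top also falls along the row: at 8.00 h the noon run reads 35.6 %, less than the spring run's 56.3 %. South-west, with E at 2.00 equiv, is therefore reckoned here to lie under 0.00297 M. From below, the readings count L free or not, so the floor reckoned from them stays at zero. The free L is then a top minus an unmeasured correction, and the shape of the row stays open until that correction is known.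

The forecast, 0.005 M, 0.00498 M, 0.00449 M, 0.00332 M and 0.00247 M, falls all the way, lies in the upper part of this bracket, on the words “I take free L = total L, though this is untested”.

The flask gives 6.00 × 10⁻⁴ M, 6.00 × 10⁻⁴ M, 6.00 × 10⁻⁴ M, 6.00 × 10⁻⁴ M and 6.00 × 10⁻⁴ M, so the row hardly changes, inside the bracket, and the south-west value is less than the 0.00297 M reckoned for it.

    G → D (k = 3.20 × 10⁻⁴ s⁻¹)
    Z + D → L (k = 0.210 L mol⁻¹ s⁻¹)
    E + D → X (k = 0.130 L mol⁻¹ s⁻¹)
    J ⇌ L, rate k4*(cs4 - [L]) while solid is left; crystals form when [L] > cs4 (solubility = 0.600 mM, k = 0.00710 s⁻¹)

The largest single effect in north is the ceiling on dissolved L: without it, [L] at the end stands at 0.00500 M instead of 6.00 × 10⁻⁴ M. Through C, the dissolved part is 7.20 % of the G charged. North, with L at 60.0 % at 12.0 h, therefore holds 52.8 % as crystals J. South-west, with L at 30.1 %, holds 22.9 % as J.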